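We decide to follow one number through this flask and to let the rest hang on it.

| setting | beta | theta | flask |
|---|---|---|---|
| substrate | 0.050 M (fed, over 3.0 min) | 0.025 M (fed, over 3.0 min) | 0.050 M (fed, over 3.0 min) |
| gas | 3.4 mM (held) | 3.4 mM (held) | 3.4 mM (held) |
| free catalyst | 0.27 mM | 0.27 mM | 0.27 mM |
| remark | the very flask that is asked about, followed so far | run made earlier |  |
| time |  |  | 30 min |

| run | time / min | target / % | open intermediate / % |
|---|---|---|---|
| beta | 0.417 | 0 | 0 |
| beta | 0.833 | 0 | 3.0 |
| beta | 1.50 | 2.2 | 9.5 |
| beta | 3.00 | 2.5 | 26.8 |
| beta | 5.00 | 7.1 | 35.5 |
| theta | 1.50 | 0.6 | 11.8 |
| theta | 3.00 | 3.3 | 28.0 |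
| theta | 6.00 | 10.9 | 36.8 |
| theta | 12.0 | 27.0 | 30.4 |
| theta | 20.0 | 42.9 | 24.0 |

(standard deviation of a reading: 1 percentage point)

- the numbers in the tables scatter by 1 percentage point (one standard deviation)
- at the start none of the gas is in solution
- percentages count the whole charge, also what has not yet gone in
- the reaction counts as stopped when no species that holds the substrate changes by six tenths of a point or more over the second half of the time

* at 30 min, what has stopped the reaction, if anything has (no working catalyst is left / forward and back rates have come level / it is still moving / all of the substrate has reacted)
* amount of target at 30 min, in percent of the substrate charged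
* amount of open intermediate at 30 min, in percent of the substrate charged

The beta run is the asked flask itself, but its readings stop at 5.00 min. The theta run, with half the charge, goes on to 20.0 min. At 3.00 min the two show 26.8% and 28.0% of open intermediate, which agree within the scatter, so we let theta stand in for the later part of the flask.

At 20.0 min theta gives s = 0.420, the open share: open intermediate as a part of all the charge not yet target. At 12.0 min it read 0.416, so we hold it steady.

Between those readings target grew by k = 0.0731 /min per unit of open intermediate, a pseudo-first-order constant. The pool not yet target therefore falls at k·s = 0.0307 /min. Started from theta's last reading and carried on to 30 min, that takes the pool to 42.0%, a fall of 15 percentage points. Our own reckoning is thus 58.0% target, 17.6% open intermediate, and a flask still moving.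

The forecast gives 56% of target (47% to 61%), less than our figure, and 18% of open intermediate (15% to 23%). It answers "it is still moving", and it reads from the runs that “the kinetics look first order in substrate”.

The flask gives 54.4% of target, 19.3% of open intermediate, and it is still moving.

    partner + catalyst intermediate → free catalyst + target (k = 127 /M/s)
    free catalyst + open intermediate ⇌ catalyst intermediate (K = 25.5 /M, k = 37.7 /M/s)
    gas ⇌ partner, rate k3*(csat - [partner]) (kL = 0.0537 /s)
    substrate + free catalyst ⇌ free catalyst + open intermediate (K = 0.800, k = 29.5 /M/s)
    partner → decomposed reagent (k = 0.0308 /s)

In this flask s comes to 0.423. At 30.0 min in this flask substrate has a half-life of 1.8 min by the forward rate alone of its step to open intermediate, shorter than the half-life of 9.99 min that we reckon for open intermediate going on to target, from the pace at which target grew over the second half of the time. Backward turnover of the step between substrate and open intermediate stands at 83% of the forward one. The neighbour with a quarter of the catalyst reaches 16.1% of target, and its s is 0.422.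

The numbers in the tables are calculated with made-up constants.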